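The butenolide ring (O1, C2, C3, C4, C5) is opened at O1–C5 and O1–C2. C5 is an allylic carbinol carbon next to the ring C3=C4 bond, so its oxygen can come from a tertiary C3 carbinol by a suprafacial 1,3-shift across C3–C4–C5; the new C5 hydroxyl then acylates the cis C2 ester. One rhenium(VII)-catalysed operation should therefore relay (R)-C3 to (S)-C5, move the alkene into the ring and close the lactone. The precursor is a (Z)-alkylidene citramalate diester (C2 methyl ester, C4 tert-butyl ester, ketone masked as dioxolane), built from (S)-lactic acid through a stereoretentive acetal-enolate aldol and a geometry-defining enol triflate carbonylation.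

Key step: step 11

Remark: ring atoms are labelled O1, C2 (lactone C=O), C3 (methyl-bearing), C4 (carboxyl-bearing) and C5 (stereocentre) as in the target, and the corresponding atoms keep these labels in all intermediates. Aldol 10 is carried as a mixture of carbinol epimers.

Step 1
Reactants: 1 (S)-lactic acid; 2 pivalaldehyde
Product: 3 (2S,5S)-2-tert-butyl-5-methyl-1,3-dioxolan-4-one
Conditions: TsOH·H2O (cat.), H2SO4 (cat.), pentane, reflux with azeotropic removal of water; crystallisation (Et2O/pentane, −78 °C)
Reagents that add atoms: none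
Why: Acid-catalysed acetalisation of the α-hydroxy acid leaves the lactate centre untouched, and the thermodynamically preferred cis acetal, purified by crystallisation, fixes (S) at the new acetal carbon.

Step 2
Reactants: 4 hexadecanolide (oxacycloheptadecan-2-one)
Product: 6 17-hydroxyheptadecan-2-one, via Weinreb amide 5 (not isolated)
Conditions: MeNH(OMe)·HCl (1.5 equiv), iPrMgCl (3.0 equiv), THF, −20 → 0 °C; then MeMgBr (3 equiv), 0 °C → rt; aq. NH4Cl
Reagents that add atoms: methylmagnesium bromide, C[Mg]Br; N,O-dimethylhydroxylamine hydrochloride, CNOC.Cl (its atoms stay only in intermediate 5)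
Why: The magnesium amide opens the lactone to Weinreb amide 5, whose chelated adduct with the Grignard reagent collapses only on work-up, so the methyl ketone should form without over-addition (Weinreb ketone synthesis in one pot).

Step 3
Reactants: 6 17-hydroxyheptadecan-2-one; 7 ethylene glycol
Product: 8 15-(2-methyl-1,3-dioxolan-2-yl)pentadecan-1-ol
Conditions: TsOH·H2O (5 mol%), toluene, reflux, azeotropic removal of water
Reagents that add atoms: none
Why: Acid-catalysed ketalisation driven by water removal masks the methyl ketone as a dioxolane that tolerates the enolate chemistry of steps 5 and 7.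

Step 4
Reactants: 8 15-(2-methyl-1,3-dioxolan-2-yl)pentadecan-1-ol
Product: 9 15-(2-methyl-1,3-dioxolan-2-yl)pentadecanal
Conditions: TEMPO (10 mol%), PhI(OAc)2 (1.1 equiv), CH2Cl2, rt
Reagents that add atoms: none
Why: The oxoammonium-mediated (TEMPO/PhI(OAc)2) oxidation of a primary alcohol stops at the aldehyde and should leave the ketal intact.

Step 5
Reactants: 3 (2S,5S)-2-tert-butyl-5-methyl-1,3-dioxolan-4-one; 9 15-(2-methyl-1,3-dioxolan-2-yl)pentadecanal
Product: 10 (2S,5R)-2-tert-butyl-5-[1-hydroxy-15-(2-methyl-1,3-dioxolan-2-yl)pentadecyl]-5-methyl-1,3-dioxolan-4-one (carbinol epimers)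
Conditions: LDA (1.05 equiv), THF, −78 °C; then 9, −78 °C; AcOH quench at −78 °C
Reagents that add atoms: none
Why: In this aldol addition the acetal carbon keeps the stereochemical information while the lactate carbon is a trigonal enolate, and the aldehyde enters anti to the tert-butyl group, i.e. with retention, which sets (R)-C3 (self-regeneration of stereocentres).

Step 6
Reactants: 10 (2S,5R)-2-tert-butyl-5-[1-hydroxy-15-(2-methyl-1,3-dioxolan-2-yl)pentadecyl]-5-methyl-1,3-dioxolan-4-one
Product: 11 (2S,5R)-2-tert-butyl-5-methyl-5-[15-(2-methyl-1,3-dioxolan-2-yl)pentadecanoyl]-1,3-dioxolan-4-one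
Conditions: Dess–Martin periodinane (1.5 equiv), pyridine, CH2Cl2, rt
Reagents that add atoms: none
Why: Dess–Martin oxidation should convert both carbinol epimers into one C4 ketone that cannot enolise towards the quaternary C3.

Step 7
Reactants: 11 (2S,5R)-2-tert-butyl-5-methyl-5-[15-(2-methyl-1,3-dioxolan-2-yl)pentadecanoyl]-1,3-dioxolan-4-one
Product: 12 (2S,5R)-2-tert-butyl-5-methyl-5-[(Z)-15-(2-methyl-1,3-dioxolan-2-yl)-1-(trifluoromethanesulfonyloxy)pentadec-1-en-1-yl]-1,3-dioxolan-4-one
Conditions: KHMDS (1.2 equiv), THF, −78 °C; then PhNTf2 (1.3 equiv), −78 → 0 °C; aq. NH4Cl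
Reagents that add atoms: N-phenylbis(trifluoromethanesulfonimide), O=S(=O)(N(c1ccccc1)S(=O)(=O)C(F)(F)F)C(F)(F)F
Why: Deprotonation is possible only at C5, and a ketone flanked by a fully substituted carbon gives the Z(O)-enolate to avoid allylic strain, so O-triflation should fix the chain cis to the triflate (stereodefined enol triflate formation).

Step 8
Reactants: 12 (2S,5R)-2-tert-butyl-5-methyl-5-[(Z)-15-(2-methyl-1,3-dioxolan-2-yl)-1-(trifluoromethanesulfonyloxy)pentadec-1-en-1-yl]-1,3-dioxolan-4-one
Product: 14 (Z)-2-[(2S,4R)-2-tert-butyl-4-methyl-5-oxo-1,3-dioxolan-4-yl]-16-(2-methyl-1,3-dioxolan-2-yl)hexadec-2-enoic acid, via mixed acetic anhydride 13 (not isolated)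
Conditions: Pd(OAc)2 (5 mol%), dppf (10 mol%), KOAc (4 equiv), CO (1 atm), DMSO, 60 °C; aq. citric acid work-up
Reagents that add atoms: carbon monoxide, [C-]#[O+]; potassium acetate, CC(=O)[O-].[K+] (the bridging oxygen of 13 stays in the carboxyl group)
Why: Palladium-catalysed hydroxycarbonylation proceeds by oxidative addition into C–OTf with retention of alkene geometry, CO insertion and acetate capture to 13, which is hydrolysed on work-up to the acid with the chain cis to the carboxyl group.

Step 9
Reactants: 14 (Z)-2-[(2S,4R)-2-tert-butyl-4-methyl-5-oxo-1,3-dioxolan-4-yl]-16-(2-methyl-1,3-dioxolan-2-yl)hexadec-2-enoic acid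
Product: 15 tert-butyl (Z)-2-[(2S,4R)-2-tert-butyl-4-methyl-5-oxo-1,3-dioxolan-4-yl]-16-(2-methyl-1,3-dioxolan-2-yl)hexadec-2-enoate
Conditions: Me2NCH(OtBu)2 (4 equiv), toluene, 80 °C
Reagents that add atoms: N,N-dimethylformamide di-tert-butyl acetal, CN(C)C(OC(C)(C)C)OC(C)(C)C
Why: O-tert-butylation of the acid with the formamide acetal under neutral conditions gives an ester that resists methoxide in step 10 and is removable by acid together with the ketal.

Step 10
Reactants: 15 tert-butyl (Z)-2-[(2S,4R)-2-tert-butyl-4-methyl-5-oxo-1,3-dioxolan-4-yl]-16-(2-methyl-1,3-dioxolan-2-yl)hexadec-2-enoate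
Product: 16 4-tert-butyl 1-methyl (R,Z)-2-hydroxy-2-methyl-3-[14-(2-methyl-1,3-dioxolan-2-yl)tetradecylidene]butanedioate
Conditions: K2CO3 (0.3 equiv), MeOH, 0 °C → rt
Reagents that add atoms: methanol, CO
Why: Base-catalysed methanolysis (transesterification) of the activated acylal lactone releases pivalaldehyde and unveils the tertiary C3 hydroxyl and the C2 methyl ester without touching C3 or the tert-butyl ester.

Step 11
Reactants: 16 4-tert-butyl 1-methyl (R,Z)-2-hydroxy-2-methyl-3-[14-(2-methyl-1,3-dioxolan-2-yl)tetradecylidene]butanedioate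
Product: 18 tert-butyl (S)-4-methyl-2-[13-(2-methyl-1,3-dioxolan-2-yl)tridecyl]-5-oxo-2,5-dihydrofuran-3-carboxylate, via transposed hydroxy diester 17 (not isolated)
Conditions: Ph3SiOReO3 (10 mol%), ClCH2CH2Cl, 40–60 °C
Reagents that add atoms: none
Why: The tertiary C3 hydroxyl exchanges onto the rhenium(VII) oxo centre to give a perrhenate ester, which undergoes a [3,3]-sigmatropic shift through a six-membered chair transition state that breaks C3–O, forms C5–O and moves the alkene from C4=C5 to C3=C4; alcohol exchange then releases 17 and the catalyst. The closest known reaction type is the rhenium(VII)-oxo-catalysed 1,3-transposition of allylic alcohols with chirality transfer and in situ trapping of the new hydroxyl. In 17 the C5 hydroxyl and the C2 methyl ester are cis on C3=C4, so the butenolide closes by 5-exo-trig acyl substitution (O1–C2, loss of methanol), which makes the sequence irreversible. The C5 configuration is controlled by the (R)-C3 carbinol together with the Z geometry of C4=C5: oxygen leaves and arrives on the same face, hydrogen takes the pseudo-axial position at C5, and the chair with the C2 ester pseudo-axial delivers (S)-C5 cis to C2. The other chair gives the (R)-alcohol trans to C2, which cannot lactonise and re-enters the equilibrium, so only the (S)-lactone should accumulate. The step needs a strictly suprafacial, non-ionising pathway, which the two ester groups on the allyl unit (they disfavour a cation), the non-acidic silyl perrhenate and the geometrically pure Z-alkene from step 7 are expected to secure.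

Step 12
Reactants: 18 tert-butyl (S)-4-methyl-2-[13-(2-methyl-1,3-dioxolan-2-yl)tridecyl]-5-oxo-2,5-dihydrofuran-3-carboxylate
Product: 19 (S)-4-methyl-5-oxo-2-(14-oxopentadecyl)-2,5-dihydrofuran-3-carboxylic acid (target)
Conditions: TFA/CH2Cl2 (1:3), H2O (5 equiv), 0 °C → rt
Reagents that add atoms: water, O
Why: Acidolysis of the tert-butyl ester (loss of 2-methylpropene) and acid hydrolysis of the dioxolane occur in one operation, and because no base is present the acidic C5–H should not epimerise.

Compound list
1 | (S)-lactic acid | C[C@H](O)C(=O)O | starting material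
2 | pivalaldehyde | CC(C)(C)C=O | starting material
3 | (2S,5S)-2-tert-butyl-5-methyl-1,3-dioxolan-4-one | C[C@@H]1O[C@H](C(C)(C)C)OC1=O | intermediate
4 | hexadecanolide (oxacycloheptadecan-2-one) | O=C1CCCCCCCCCCCCCCCO1 | starting material
5 | 16-hydroxy-N-methoxy-N-methylhexadecanamide | CON(C)C(=O)CCCCCCCCCCCCCCCO | intermediate (not isolated)
6 | 17-hydroxyheptadecan-2-one | CC(=O)CCCCCCCCCCCCCCCO | intermediate
7 | ethylene glycol | OCCO | starting material
8 | 15-(2-methyl-1,3-dioxolan-2-yl)pentadecan-1-ol | CC1(CCCCCCCCCCCCCCCO)OCCO1 | intermediate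
9 | 15-(2-methyl-1,3-dioxolan-2-yl)pentadecanal | CC1(CCCCCCCCCCCCCCC=O)OCCO1 | intermediate
10 | (2S,5R)-2-tert-butyl-5-[1-hydroxy-15-(2-methyl-1,3-dioxolan-2-yl)pentadecyl]-5-methyl-1,3-dioxolan-4-one (carbinol epimers) | C[C@]1(C(O)CCCCCCCCCCCCCCC2(C)OCCO2)O[C@H](C(C)(C)C)OC1=O | intermediate
11 | (2S,5R)-2-tert-butyl-5-methyl-5-[15-(2-methyl-1,3-dioxolan-2-yl)pentadecanoyl]-1,3-dioxolan-4-one | C[C@]1(C(=O)CCCCCCCCCCCCCCC2(C)OCCO2)O[C@H](C(C)(C)C)OC1=O | intermediate
12 | (2S,5R)-2-tert-butyl-5-methyl-5-[(Z)-15-(2-methyl-1,3-dioxolan-2-yl)-1-(trifluoromethanesulfonyloxy)pentadec-1-en-1-yl]-1,3-dioxolan-4-one | C[C@]1(/C(OS(=O)(=O)C(F)(F)F)=C/CCCCCCCCCCCCCC2(C)OCCO2)O[C@H](C(C)(C)C)OC1=O | intermediate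
13 | acetic (Z)-2-[(2S,4R)-2-tert-butyl-4-methyl-5-oxo-1,3-dioxolan-4-yl]-16-(2-methyl-1,3-dioxolan-2-yl)hexadec-2-enoic anhydride | C[C@]1(/C(C(=O)OC(C)=O)=C/CCCCCCCCCCCCCC2(C)OCCO2)O[C@H](C(C)(C)C)OC1=O | intermediate (not isolated)
14 | (Z)-2-[(2S,4R)-2-tert-butyl-4-methyl-5-oxo-1,3-dioxolan-4-yl]-16-(2-methyl-1,3-dioxolan-2-yl)hexadec-2-enoic acid | C[C@]1(/C(C(=O)O)=C/CCCCCCCCCCCCCC2(C)OCCO2)O[C@H](C(C)(C)C)OC1=O | intermediate
15 | tert-butyl (Z)-2-[(2S,4R)-2-tert-butyl-4-methyl-5-oxo-1,3-dioxolan-4-yl]-16-(2-methyl-1,3-dioxolan-2-yl)hexadec-2-enoate | C[C@]1(/C(C(=O)OC(C)(C)C)=C/CCCCCCCCCCCCCC2(C)OCCO2)O[C@H](C(C)(C)C)OC1=O | intermediate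
16 | 4-tert-butyl 1-methyl (R,Z)-2-hydroxy-2-methyl-3-[14-(2-methyl-1,3-dioxolan-2-yl)tetradecylidene]butanedioate | CC1(CCCCCCCCCCCCC/C=C(\C(=O)OC(C)(C)C)[C@@](C)(O)C(=O)OC)OCCO1 | intermediate (precursor of the key step)
17 | 1-tert-butyl 4-methyl (E)-2-[(S)-1-hydroxy-14-(2-methyl-1,3-dioxolan-2-yl)tetradecyl]-3-methylbut-2-enedioate | CC1(CCCCCCCCCCCCC[C@H](O)/C(C(=O)OC(C)(C)C)=C(/C)C(=O)OC)OCCO1 | intermediate (not isolated)
18 | tert-butyl (S)-4-methyl-2-[13-(2-methyl-1,3-dioxolan-2-yl)tridecyl]-5-oxo-2,5-dihydrofuran-3-carboxylate | CC1(CCCCCCCCCCCCC[C@@H]2OC(=O)C(C)=C2C(=O)OC(C)(C)C)OCCO1 | intermediate (product of the key step)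
19 | (S)-4-methyl-5-oxo-2-(14-oxopentadecyl)-2,5-dihydrofuran-3-carboxylic acid | CC(=O)CCCCCCCCCCCCC[C@@H]1OC(=O)C(C)=C1C(=O)O | target

Total step count: 12. Longest linear sequence: 11 steps (4 → 19, steps 2–12).

Steps most likely to fail

Step 11. The sigmatropic shift may be too slow because the allyl unit carries two ester groups and the α-hydroxy ester may bind rhenium. Forcing it with heat or a more acidic rhenium source could open an ionising pathway that erodes the C3 → C5 chirality transfer, or strip the acid-labile groups early. The fallback sets out from 16 and returns at 18, and sets C5 by reagent control instead of relay. Buffered pyridinium chlorochromate (NaOAc, CH2Cl2) should effect an oxidative 1,3-transposition of the tertiary allylic alcohol (Babler–Dauben oxidation), pulled forward by irreversible oxidation of the transposed chromate, to give 1-tert-butyl 4-methyl (E)-3-methyl-2-[14-(2-methyl-1,3-dioxolan-2-yl)tetradecanoyl]but-2-enedioate F1; any Z isomer would be equilibrated with catalytic iodine. Corey–Bakshi–Shibata reduction of the C5 ketone with the (R)-oxazaborolidine and catecholborane at low temperature is expected to give (S)-configured 17, which should lactonise to 18 on mildly acidic work-up.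

Step 8. Acetate capture of the hindered acyl–palladium species may be slow, so that triflate hydrolysis or attack of acetate on the acylal could compete. The fallback sets out from 12 and returns at 14. It reverses the polarity of the C1 introduction: cobalt- or nickel-catalysed reductive carboxylation of the alkenyl triflate with CO2 (Mn powder, Et4NI, DMA, rt) generates a nucleophilic alkenyl–metal species that captures CO2 directly, with no CO and no acetate. It makes no new compound (F0).

Step 10. Methoxide may add in conjugate fashion at C5 and expel the C3 oxygen, an addition–elimination that would transpose the oxygen without stereocontrol, or the hindered acylal may open only sluggishly. The fallback sets out from 15 and returns at 16. It replaces transesterification by saponification and re-esterification: LiOH in THF/H2O at 0 °C should open the acylal to (R,Z)-3-(tert-butoxycarbonyl)-2-hydroxy-2-methyl-17-(2-methyl-1,3-dioxolan-2-yl)heptadec-3-enoic acid F2, and trimethylsilyldiazomethane (toluene/MeOH) would then methylate the free acid to 16.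

Further compounds
F1 | step 11 | 1-tert-butyl 4-methyl (E)-3-methyl-2-[14-(2-methyl-1,3-dioxolan-2-yl)tetradecanoyl]but-2-enedioate | CC1(CCCCCCCCCCCCCC(=O)/C(C(=O)OC(C)(C)C)=C(/C)C(=O)OC)OCCO1
F0 | step 8 | none | none
F2 | step 10 | (R,Z)-3-(tert-butoxycarbonyl)-2-hydroxy-2-methyl-17-(2-methyl-1,3-dioxolan-2-yl)heptadec-3-enoic acid | CC1(CCCCCCCCCCCCC/C=C(\C(=O)OC(C)(C)C)[C@@](C)(O)C(=O)O)OCCO1
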